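Everything rests on taking ring C apart at its single methylene: C2 lies between the ring oxygen O1 and the tertiary carbinol carbon C3, so removing it with the O1–C2 and C2–C3 bonds leaves a 2-hydroxybenzil whose two ketone carbons are C3 and C4. In one operation a sulfoxonium methylide, steered by chiral LaLi3(binaphthoxide)3, transfers CH2 to the C3 ketone and the neighbouring phenoxide opens the resulting oxirane, so ring C, two skeletal bonds and the (3R) carbinol centre arise together. The precursor is an achiral ring A/ring B 1,2-diketone with one free ortho phenol, the remaining phenols being masked as a MOM ether and a catechol acetonide.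

Key step: step 11

Remark: the face selectivity of the lanthanum catalyst towards a 1,2-diketone cannot be derived from precedent; the route is written for the binaphthoxide enantiomer that proves to favour the Re face of C3=O.

Step 1
Reactants: 1 pyrogallol
Product: 2 2,2-dimethyl-1,3-benzodioxol-4-ol
Conditions: Me2C(OMe)2, p-TsOH·H2O (cat.), toluene, reflux (MeOH distilled off)
Reagents that add atoms: 2,2-dimethoxypropane, COC(C)(C)OC
Why: Acid-catalysed transketalization, in which the five-membered isopropylidene ketal can only bridge two adjacent hydroxyls and so leaves exactly one phenol free.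

Step 2
Reactants: 2 pyrogallol acetonide; 3 prenyl bromide (1-bromo-3-methylbut-2-ene)
Product: 4 2,2-dimethyl-4-[(3-methylbut-2-en-1-yl)oxy]-1,3-benzodioxole
Conditions: K2CO3, acetone, reflux
Reagents that add atoms: prenyl bromide (compound 3), CC(C)=CCBr
Why: Williamson ether synthesis, the phenoxide displacing bromide at the primary allylic carbon.

Step 3
Reactants: 4 aryl prenyl ether
Product: 5 2,2-dimethyl-5-(2-methylbut-3-en-2-yl)-1,3-benzodioxol-4-ol
Conditions: PhNEt2, 185 °C, sealed tube, argon
Reagents that add atoms: none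
Why: Aromatic Claisen rearrangement, a [3,3] shift to the only free ortho carbon (C5) that inverts the prenyl unit into the 1,1-dimethylallyl group before enolization restores the phenol.

Step 4
Reactants: 5 ortho-(1,1-dimethylallyl)phenol
Product: 6 4-methoxy-2,2-dimethyl-5-(2-methylbut-3-en-2-yl)-1,3-benzodioxole
Conditions: MeI, K2CO3, DMF, 40 °C
Reagents that add atoms: iodomethane, CI
Why: Williamson O-methylation of the phenoxide, which also removes the free phenol that could otherwise add to the neighbouring alkene.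

Step 5
Reactants: 6 ring-B methyl ether
Product: 8 7-bromo-4-methoxy-2,2-dimethyl-5-(2-methylbut-3-en-2-yl)-1,3-benzodioxole, via aryllithium 7 (not isolated)
Conditions: n-BuLi, TMEDA, THF, −78 → 0 °C; then BrCCl2CCl2Br, −78 °C → rt
Reagents that add atoms: 1,2-dibromo-1,1,2,2-tetrachloroethane, BrC(Cl)(Cl)C(Cl)(Cl)Br
Why: Directed ortho-metalation followed by bromine transfer to the aryllithium, regioselective because C7–H is the only ring hydrogen next to an oxygen, so that an electrophilic bromination with its site and alkene problems is avoided.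

Step 6
Reactants: 9 2',4'-dihydroxyacetophenone
Product: 10 1-[2-hydroxy-4-(methoxymethoxy)phenyl]ethan-1-one
Conditions: MOMCl (1.1 equiv), K2CO3, acetone, 0 °C → rt
Reagents that add atoms: chloromethyl methyl ether, COCCl
Why: Williamson-type O-alkylation, selective for the 4-hydroxyl because the 2-hydroxyl is tied up in a hydrogen bond to the ketone and is far less nucleophilic.

Step 7
Reactants: 10 4-O-MOM acetophenone
Product: 11 1-{2-[(4-methoxyphenyl)methoxy]-4-(methoxymethoxy)phenyl}ethan-1-one
Conditions: PMBCl, K2CO3, n-Bu4NI (cat.), DMF, 60 °C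
Reagents that add atoms: 4-methoxybenzyl chloride, COc1ccc(CCl)cc1
Why: Williamson ether synthesis under conditions forcing enough to alkylate the chelated phenol, installing a group that is later removed oxidatively without touching the acetals.

Step 8
Reactants: 11 ring-A acetophenone; 8 ring-B bromide
Product: 12 2-[7-methoxy-2,2-dimethyl-6-(2-methylbut-3-en-2-yl)-1,3-benzodioxol-4-yl]-1-{2-[(4-methoxyphenyl)methoxy]-4-(methoxymethoxy)phenyl}ethan-1-one
Conditions: Pd2(dba)3 (2 mol%), XPhos (5 mol%), NaOt-Bu (2.2 equiv), toluene, 80 °C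
Reagents that add atoms: none
Why: Palladium-catalysed α-arylation of a methyl ketone with an aryl bromide, which should stop at monoarylation because the product rests as its hindered enolate and in which the neopentyl-type vinyl group is too encumbered to compete by a Heck pathway.

Step 9
Reactants: 12 deoxybenzoin
Product: 13 1-{2-[(4-methoxyphenyl)methoxy]-4-(methoxymethoxy)phenyl}-2-[7-methoxy-2,2-dimethyl-6-(2-methylbut-3-en-2-yl)-1,3-benzodioxol-4-yl]ethane-1,2-dione
Conditions: SeO2 (1.5 equiv), 1,4-dioxane/pyridine (10:1), 90 °C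
Reagents that add atoms: selenium dioxide, O=[Se]=O
Why: Riley oxidation of the doubly activated methylene of a deoxybenzoin to the 1,2-diketone, safe for the 1,1-dimethylallyl group because it has no allylic hydrogen and buffered by pyridine for the acetals.

Step 10
Reactants: 13 PMB-protected benzil
Product: 14 1-[2-hydroxy-4-(methoxymethoxy)phenyl]-2-[7-methoxy-2,2-dimethyl-6-(2-methylbut-3-en-2-yl)-1,3-benzodioxol-4-yl]ethane-1,2-dione
Conditions: DDQ (1.3 equiv), CH2Cl2/pH 7 buffer (10:1), 0 °C → rt
Reagents that add atoms: none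
Why: Oxidative cleavage of the 4-methoxybenzyl ether by hydride abstraction and hydrolysis of the resulting oxocarbenium ion, a neutral process that should spare the MOM ether, the acetonide and the alkene.

Step 11
Reactants: 14 2-hydroxybenzil; 15 trimethylsulfoxonium iodide
Product: 18 (3R)-3-hydroxy-3-[7-methoxy-2,2-dimethyl-6-(2-methylbut-3-en-2-yl)-1,3-benzodioxol-4-yl]-7-(methoxymethoxy)-2,3-dihydro-4H-chromen-4-one, via sodium phenoxide 16 (not isolated), via oxirane 17 (not isolated)
Conditions: NaH (1.0 equiv), THF, 0 °C; then LaLi3(binaphthoxide)3 (10 mol%, as whichever enantiomer delivers the 3R product), [2,4,6-(MeO)3C6H2]3P=O (10 mol%), 5 Å MS, Me2S(O)=CH2 (1.2 equiv, from 15 + NaH, THF), rt → 40 °C; aq. NH4Cl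
Reagents that add atoms: trimethylsulfoxonium iodide (compound 15), C[S+](C)(C)=O.[I-]
Why: Proposed new method: the ylide carbon adds to the C3 ketone of the open-chain phenoxide 16, the betaine closes 3-exo-tet with loss of dimethyl sulfoxide to oxirane 17 (C2–C3 bond), and the ortho phenoxide then opens 17 by backside attack at its primary carbon (O1–C2 bond), closing pyranone ring C in the mode called 6-endo for epoxides (both oxirane carbons end in the ring; counted by the breaking C2–O bond alone it is 6-exo-tet), the 5-exo alternative at the fully substituted C3 being blocked. The closest known reactions are the LaLi3(binaphthoxide)3/triarylphosphine oxide catalysed Corey–Chaykovsky epoxidation of aryl methyl ketones and the base-induced cyclization of 2-hydroxyaryl oxiranyl ketones to 3-hydroxychromanones (the Algar–Flynn–Oyamada manifold); what is new is a 1,2-diketone whose reacting carbonyl carries two large flat groups. The C3 stereocentre is set in the C–C bond formation by the chiral binaphthoxide catalyst, which has to deliver CH2 to the Re face of C3=O (O > aroyl C4 > aryl C1'), plausibly with lanthanum holding the substrate as a phenoxide/C4 carbonyl chelate while a lithium naphthoxide site orients the ylide. Because ring closure breaks no bond at C3, the configuration from the addition is carried into the product as 3R. The step needs site selectivity for C3 over C4, which the substrate secures through the phenoxide: it turns the C4 carbonyl into a vinylogous carboxylate (reinforced by the para MOM ether), keeps the diketone out of its ring-closed hemiketal form, and leaves C3=O, flanked only by the tied-back dioxole oxygen, as the electrophile. The ylide is held to a slight excess so that neither oxirane 17 nor the product ketone is homologated further.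

Step 12
Reactants: 18 protected (3R)-3-hydroxyisoflavanone
Product: 19 (3R)-3-[2,3-dihydroxy-4-methoxy-5-(2-methylbut-3-en-2-yl)phenyl]-3,7-dihydroxy-2,3-dihydro-4H-chromen-4-one
Conditions: HCl (3 M in MeOH), 45 °C
Reagents that add atoms: none
Why: Acid-catalysed transacetalization to methanol should cleave the isopropylidene ketal and the MOM acetal through their oxocarbenium ions, while the C3 carbinol is shielded from ionization by the adjacent carbonyl, has no epimerizable hydrogen, and the monosubstituted alkene is not protonated at this acidity.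

Compound list
1 | pyrogallol (benzene-1,2,3-triol) | Oc1cccc(O)c1O | starting material
2 | 2,2-dimethyl-1,3-benzodioxol-4-ol | CC1(C)Oc2cccc(O)c2O1 | intermediate
3 | prenyl bromide (1-bromo-3-methylbut-2-ene) | CC(C)=CCBr | starting material
4 | 2,2-dimethyl-4-[(3-methylbut-2-en-1-yl)oxy]-1,3-benzodioxole | CC(C)=CCOc1cccc2OC(C)(C)Oc12 | intermediate
5 | 2,2-dimethyl-5-(2-methylbut-3-en-2-yl)-1,3-benzodioxol-4-ol | C=CC(C)(C)c1ccc2OC(C)(C)Oc2c1O | intermediate
6 | 4-methoxy-2,2-dimethyl-5-(2-methylbut-3-en-2-yl)-1,3-benzodioxole | C=CC(C)(C)c1ccc2OC(C)(C)Oc2c1OC | intermediate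
7 | [7-methoxy-2,2-dimethyl-6-(2-methylbut-3-en-2-yl)-1,3-benzodioxol-4-yl]lithium (not isolated) | C=CC(C)(C)c1cc([Li])c2OC(C)(C)Oc2c1OC | intermediate
8 | 7-bromo-4-methoxy-2,2-dimethyl-5-(2-methylbut-3-en-2-yl)-1,3-benzodioxole | C=CC(C)(C)c1cc(Br)c2OC(C)(C)Oc2c1OC | intermediate
9 | 2',4'-dihydroxyacetophenone | CC(=O)c1ccc(O)cc1O | starting material
10 | 1-[2-hydroxy-4-(methoxymethoxy)phenyl]ethan-1-one | CC(=O)c1ccc(OCOC)cc1O | intermediate
11 | 1-{2-[(4-methoxyphenyl)methoxy]-4-(methoxymethoxy)phenyl}ethan-1-one | CC(=O)c1ccc(OCOC)cc1OCc1ccc(OC)cc1 | intermediate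
12 | 2-[7-methoxy-2,2-dimethyl-6-(2-methylbut-3-en-2-yl)-1,3-benzodioxol-4-yl]-1-{2-[(4-methoxyphenyl)methoxy]-4-(methoxymethoxy)phenyl}ethan-1-one | C=CC(C)(C)c1cc(CC(=O)c3ccc(OCOC)cc3OCc4ccc(OC)cc4)c2OC(C)(C)Oc2c1OC | intermediate
13 | 1-{2-[(4-methoxyphenyl)methoxy]-4-(methoxymethoxy)phenyl}-2-[7-methoxy-2,2-dimethyl-6-(2-methylbut-3-en-2-yl)-1,3-benzodioxol-4-yl]ethane-1,2-dione | C=CC(C)(C)c1cc(C(=O)C(=O)c3ccc(OCOC)cc3OCc4ccc(OC)cc4)c2OC(C)(C)Oc2c1OC | intermediate
14 | 1-[2-hydroxy-4-(methoxymethoxy)phenyl]-2-[7-methoxy-2,2-dimethyl-6-(2-methylbut-3-en-2-yl)-1,3-benzodioxol-4-yl]ethane-1,2-dione | C=CC(C)(C)c1cc(C(=O)C(=O)c3ccc(OCOC)cc3O)c2OC(C)(C)Oc2c1OC | intermediate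
15 | trimethylsulfoxonium iodide | C[S+](C)(C)=O.[I-] | starting material
16 | sodium 2-{2-[7-methoxy-2,2-dimethyl-6-(2-methylbut-3-en-2-yl)-1,3-benzodioxol-4-yl]-2-oxoacetyl}-5-(methoxymethoxy)phenolate (not isolated) | C=CC(C)(C)c1cc(C(=O)C(=O)c3ccc(OCOC)cc3[O-])c2OC(C)(C)Oc2c1OC.[Na+] | intermediate
17 | sodium 2-{[(2R)-2-[7-methoxy-2,2-dimethyl-6-(2-methylbut-3-en-2-yl)-1,3-benzodioxol-4-yl]oxiran-2-yl]carbonyl}-5-(methoxymethoxy)phenolate (not isolated) | C=CC(C)(C)c1cc([C@@]3(C(=O)c4ccc(OCOC)cc4[O-])OC3)c2OC(C)(C)Oc2c1OC.[Na+] | intermediate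
18 | (3R)-3-hydroxy-3-[7-methoxy-2,2-dimethyl-6-(2-methylbut-3-en-2-yl)-1,3-benzodioxol-4-yl]-7-(methoxymethoxy)-2,3-dihydro-4H-chromen-4-one | C=CC(C)(C)c1cc([C@@]3(O)COc4cc(OCOC)ccc4C3=O)c2OC(C)(C)Oc2c1OC | intermediate
19 | (3R)-3-[2,3-dihydroxy-4-methoxy-5-(2-methylbut-3-en-2-yl)phenyl]-3,7-dihydroxy-2,3-dihydro-4H-chromen-4-one | C=CC(C)(C)c1cc([C@@]2(O)COc3cc(O)ccc3C2=O)c(O)c(O)c1OC | target

Total step count: 12.
Longest linear sequence: 10 steps (steps 1–5, then 8–12); ring A is prepared in a 2-step side branch (steps 6–7).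

Steps most likely to fail

1. Step 11. Facial discrimination may be poor because the catalyst must tell an aryl from an aroyl group. Uncatalysed ylide addition to the activated diketone may outrun the catalysed path. The betaine may shift its acyl group instead of closing. The sodium phenoxide may disturb the catalyst assembly. Fallback by known chemistry, setting out from 12 and coming back at 18: the PMB ether of 12 would be cleaved with DDQ in wet CH2Cl2 to give 1-[2-hydroxy-4-(methoxymethoxy)phenyl]-2-[7-methoxy-2,2-dimethyl-6-(2-methylbut-3-en-2-yl)-1,3-benzodioxol-4-yl]ethan-1-one F1. Heating this with paraformaldehyde and Et2NH in MeOH (Mannich condensation, amine elimination and oxa-Michael closure) should give racemic 3-[7-methoxy-2,2-dimethyl-6-(2-methylbut-3-en-2-yl)-1,3-benzodioxol-4-yl]-7-(methoxymethoxy)-2,3-dihydro-4H-chromen-4-one F2. Its potassium enolate (KHMDS, THF, −78 °C) would then be hydroxylated with an enantiopure (8,8-dichlorocamphorylsulfonyl)oxaziridine, the reagent enantiomer being chosen to deliver oxygen to the face that gives 3R, so that reagent-controlled enolate hydroxylation of a 3-substituted chromanone leads to 18.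

2. Step 12. Acid strong enough to open the aryl acetonide may also ionize the C3 carbinol (dehydration towards the isoflavone or erosion of enantiopurity) or add to the alkene, or the acetonide may be cleaved only in part. Fallback, setting out from 8 and coming back at 19, replaces the acetonide by more labile MOM ethers before the fragments are joined. Methanolic HCl at 60 °C would convert the robust bromide 8 into 6-bromo-3-methoxy-4-(2-methylbut-3-en-2-yl)benzene-1,2-diol F3, and MOMCl/NaH in DMF would give 1-bromo-4-methoxy-2,3-bis(methoxymethoxy)-5-(2-methylbut-3-en-2-yl)benzene F4. The chemistry of steps 8–11 would then be repeated: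
- α-arylation of 11 to 1-{2-[(4-methoxyphenyl)methoxy]-4-(methoxymethoxy)phenyl}-2-[4-methoxy-2,3-bis(methoxymethoxy)-5-(2-methylbut-3-en-2-yl)phenyl]ethan-1-one F5;
- SeO2 oxidation to 1-{2-[(4-methoxyphenyl)methoxy]-4-(methoxymethoxy)phenyl}-2-[4-methoxy-2,3-bis(methoxymethoxy)-5-(2-methylbut-3-en-2-yl)phenyl]ethane-1,2-dione F6;
- DDQ cleavage to 1-[2-hydroxy-4-(methoxymethoxy)phenyl]-2-[4-methoxy-2,3-bis(methoxymethoxy)-5-(2-methylbut-3-en-2-yl)phenyl]ethane-1,2-dione F7;
- the ylide annulation to (3R)-3-hydroxy-3-[4-methoxy-2,3-bis(methoxymethoxy)-5-(2-methylbut-3-en-2-yl)phenyl]-7-(methoxymethoxy)-2,3-dihydro-4H-chromen-4-one F8.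

All three MOM ethers should then fall to dilute methanolic HCl at room temperature, giving 19.

3. Step 3. At the temperature of the rearrangement the liberated phenol may undergo a further (abnormal) Claisen shift, cyclize onto the new alkene, or the ether may simply lose its prenyl group. Fallback, setting out from 4 and coming back at 6, traps the phenol as it forms: heating 4 in PhNEt2 at 185 °C with Ac2O and NaOAc should give 2,2-dimethyl-5-(2-methylbut-3-en-2-yl)-1,3-benzodioxol-4-yl acetate F9. Treating this in one flask with K2CO3/MeOH and then MeI would deacetylate and methylate the phenoxide to 6 without the free phenol ever being heated.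

Further compounds
F1 | step 11 | 1-[2-hydroxy-4-(methoxymethoxy)phenyl]-2-[7-methoxy-2,2-dimethyl-6-(2-methylbut-3-en-2-yl)-1,3-benzodioxol-4-yl]ethan-1-one | C=CC(C)(C)c1cc(CC(=O)c3ccc(OCOC)cc3O)c2OC(C)(C)Oc2c1OC
F2 | step 11 | racemic 3-[7-methoxy-2,2-dimethyl-6-(2-methylbut-3-en-2-yl)-1,3-benzodioxol-4-yl]-7-(methoxymethoxy)-2,3-dihydro-4H-chromen-4-one | C=CC(C)(C)c1cc(C3COc4cc(OCOC)ccc4C3=O)c2OC(C)(C)Oc2c1OC
F3 | step 12 | 6-bromo-3-methoxy-4-(2-methylbut-3-en-2-yl)benzene-1,2-diol | C=CC(C)(C)c1cc(Br)c(O)c(O)c1OC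
F4 | step 12 | 1-bromo-4-methoxy-2,3-bis(methoxymethoxy)-5-(2-methylbut-3-en-2-yl)benzene | C=CC(C)(C)c1cc(Br)c(OCOC)c(OCOC)c1OC
F5 | step 12 | 1-{2-[(4-methoxyphenyl)methoxy]-4-(methoxymethoxy)phenyl}-2-[4-methoxy-2,3-bis(methoxymethoxy)-5-(2-methylbut-3-en-2-yl)phenyl]ethan-1-one | C=CC(C)(C)c1cc(CC(=O)c2ccc(OCOC)cc2OCc2ccc(OC)cc2)c(OCOC)c(OCOC)c1OC
F6 | step 12 | 1-{2-[(4-methoxyphenyl)methoxy]-4-(methoxymethoxy)phenyl}-2-[4-methoxy-2,3-bis(methoxymethoxy)-5-(2-methylbut-3-en-2-yl)phenyl]ethane-1,2-dione | C=CC(C)(C)c1cc(C(=O)C(=O)c2ccc(OCOC)cc2OCc2ccc(OC)cc2)c(OCOC)c(OCOC)c1OC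
F7 | step 12 | 1-[2-hydroxy-4-(methoxymethoxy)phenyl]-2-[4-methoxy-2,3-bis(methoxymethoxy)-5-(2-methylbut-3-en-2-yl)phenyl]ethane-1,2-dione | C=CC(C)(C)c1cc(C(=O)C(=O)c2ccc(OCOC)cc2O)c(OCOC)c(OCOC)c1OC
F8 | step 12 | (3R)-3-hydroxy-3-[4-methoxy-2,3-bis(methoxymethoxy)-5-(2-methylbut-3-en-2-yl)phenyl]-7-(methoxymethoxy)-2,3-dihydro-4H-chromen-4-one | C=CC(C)(C)c1cc([C@@]2(O)COc3cc(OCOC)ccc3C2=O)c(OCOC)c(OCOC)c1OC
F9 | step 3 | 2,2-dimethyl-5-(2-methylbut-3-en-2-yl)-1,3-benzodioxol-4-yl acetate | CC(=O)Oc1c(C(C)(C)C=C)ccc2OC(C)(C)Oc12
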